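**Retrosynthetic overview**
1. Target 10 ⇐ 9: mono-O-methylation of one of the two homotopic 7-OH groups of a C2-symmetric tetraphenol; 9 ⇐ 8 by debenzylation.
2. 8 ⇐ 6: both pyranone (C) rings are opened at O1–C2 and O1''–C2'' to an α,α'-linked bichalcone. Forward, a twofold asymmetric oxa-Michael closure (the chalcone→flavanone isomerisation of flavonoid biosynthesis) sets all four stereocentres.
3. 6 ⇐ 3 + 2 × 4: the two C2=C3-precursor alkenes come from a twofold aldol condensation; the C3–C3'' bond is already the CH2–CH2 bond of a 1,4-diketone.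
4. 3 ⇐ 2 × 1: oxidative enolate homocoupling of a protected phloroacetophenone.
5. Ring order: A and B rings are bought; the two C rings are closed one after the other in the same flask in step 3.

**Assumptions**
- The SMILES is read as (2R,3R,2''R,3''R), i.e. H-2/H-3 cis in both flavanone units, with two homochiral halves.
- The presumed biosynthesis is taken as: α,α'-linked chalcone dimer → twofold chalcone–flavanone ring closure → O-methylation.
- The squaramide pseudoenantiomer that gives 2R is meant; the sense of induction must be established on the first run.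
- Compound 1 is a catalogue compound (otherwise one step from 2',4',6'-trihydroxyacetophenone, BnBr, K2CO3).

**Route**

Step 1
Reactants: 1 1-[2,4-bis(benzyloxy)-6-hydroxyphenyl]ethan-1-one (two molecules)
Product: 3 1,4-bis[2,4-bis(benzyloxy)-6-hydroxyphenyl]butane-1,4-dione, via dilithium phenoxide-enolate 2 (not isolated)
Conditions: LDA (2.2 equiv), THF, −78 °C; CuCl2 (1.1 equiv), DMF, −78 °C → rt; aq. NH4Cl
Reagents that add atoms: none
Why: Saegusa-type oxidative homocoupling of a ketone lithium enolate: Cu(II) oxidises the electron-rich enolate carbon of the dianion (not the acyl-deactivated phenoxide) to an α-keto radical that dimerises to the symmetrical 1,4-diketone; no stereocentre is formed.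

Step 2
Reactants: 3 1,4-bis[2,4-bis(benzyloxy)-6-hydroxyphenyl]butane-1,4-dione, 4 4-methoxybenzaldehyde (3 equiv)
Product: 6 (2E,3E)-1,4-bis[2,4-bis(benzyloxy)-6-hydroxyphenyl]-2,3-bis(4-methoxybenzylidene)butane-1,4-dione, via mono-arylidene diketone 5 (not isolated)
Conditions: KOH (50% aq.), EtOH, rt, 48–72 h; then AcOH, 0 °C
Reagents that add atoms: none
Why: Twofold Claisen–Schmidt (crossed aldol) condensation: both CH2 groups are α to an aryl ketone, the aldehyde cannot enolise, the strongly basic medium keeps both 2'-OH groups as phenoxides so the chalcone arms stay open, and no acid is present to trigger Paal–Knorr furan formation; the E geometry (aryl trans to aroyl) is thermodynamic.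

Step 3
Reactants: 6 (2E,3E)-1,4-bis[2,4-bis(benzyloxy)-6-hydroxyphenyl]-2,3-bis(4-methoxybenzylidene)butane-1,4-dione
Product: 8 (2R,3R,2''R,3''R)-5,5'',7,7''-tetrakis(benzyloxy)-2,2''-bis(4-methoxyphenyl)-[3,3''-bichromane]-4,4''-dione, via mono-cyclised flavanone-chalcone 7 (not isolated)
Conditions: quinine- or quinidine-derived 3,5-(CF3)2C6H3-squaramide (10 mol %, whichever delivers 2R), PhMe, −20 → 0 °C
Reagents that add atoms: none
Why: Proposed new method: a twofold catalytic asymmetric 6-endo-trig oxa-Michael closure of an α,α'-bichalcone, closest to the known cinchona-thiourea/squaramide cyclisations of α-substituted (α-alkoxycarbonyl) 2'-hydroxychalcones to flavanones; the quinuclidine deprotonates the phenol while the squaramide binds the enone carbonyl, so the catalyst sets C2 and then C2'' as R, and each resulting 3-substituted chromen-4-olate, whose 2-aryl group sits pseudo-axial to avoid A(1,2) strain, is protonated by the quinuclidinium on the face opposite that aryl group, giving the 2,3-cis (2R,3R) relationship kinetically in each ring; two catalyst-controlled events turn the (2R,2''S) error into a separable diastereomer and raise the ee of the C2-symmetric product, and the product has no free phenol and is kept cold in a non-polar solvent so it does not re-open or epimerise.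

Step 4
Reactants: 8 (2R,3R,2''R,3''R)-5,5'',7,7''-tetrakis(benzyloxy)-2,2''-bis(4-methoxyphenyl)-[3,3''-bichromane]-4,4''-dione
Product: 9 (2R,3R,2''R,3''R)-5,5'',7,7''-tetrahydroxy-2,2''-bis(4-methoxyphenyl)-[3,3''-bichromane]-4,4''-dione
Conditions: H2 (1 atm), 10% Pd/C, EtOAc–MeOH, rt
Reagents that add atoms: none
Why: Catalytic hydrogenolysis of the four benzyl ethers under neutral conditions; the chelated aryl ketones and the cyclic O1–C2 ether react far more slowly at 1 atm, and with no acid or base present the cis C2/C3 centres cannot epimerise by enolisation or retro-oxa-Michael opening.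

Step 5
Reactants: 9 (2R,3R,2''R,3''R)-5,5'',7,7''-tetrahydroxy-2,2''-bis(4-methoxyphenyl)-[3,3''-bichromane]-4,4''-dione
Product: 10 (2R,3R,2''R,3''R)-5,5'',7-trihydroxy-7''-methoxy-2,2''-bis(4-methoxyphenyl)-[3,3''-bichromane]-4,4''-dione
Conditions: TMSCHN2 (1.0 equiv), MeOH–PhMe (1:4), 0 °C → rt; recovered 9 recycled
Reagents that add atoms: (trimethylsilyl)diazomethane C[Si](C)(C)C=[N+]=[N-]
Why: Desymmetrising O-methylation with a diazoalkane: only the two 7-OH groups (vinylogous acids) protonate the reagent while the 5-OH groups are chelated to C4=O, and because 9 is C2-symmetric the two 7-OH groups are homotopic, so mono-methylation gives a single compound (statistical, about 45–50 % per pass); the neutral conditions leave all four stereocentres untouched.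

**Compound list**
1 | 1-[2,4-bis(benzyloxy)-6-hydroxyphenyl]ethan-1-one | CC(=O)c1c(O)cc(OCc2ccccc2)cc1OCc1ccccc1 | starting material
2 | dilithium phenoxide-enolate of 1 | [Li+].[Li+].C=C([O-])c1c([O-])cc(OCc2ccccc2)cc1OCc1ccccc1 | intermediate
3 | 1,4-bis[2,4-bis(benzyloxy)-6-hydroxyphenyl]butane-1,4-dione | O=C(CCC(=O)c1c(O)cc(OCc2ccccc2)cc1OCc1ccccc1)c1c(O)cc(OCc2ccccc2)cc1OCc1ccccc1 | intermediate
4 | 4-methoxybenzaldehyde | COc1ccc(C=O)cc1 | starting material
5 | (E)-1,4-bis[2,4-bis(benzyloxy)-6-hydroxyphenyl]-2-(4-methoxybenzylidene)butane-1,4-dione | O=C(c1c(O)cc(OCc2ccccc2)cc1OCc1ccccc1)/C(=C/c1ccc(OC)cc1)CC(=O)c1c(O)cc(OCc2ccccc2)cc1OCc1ccccc1 | intermediate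
6 | (2E,3E)-1,4-bis[2,4-bis(benzyloxy)-6-hydroxyphenyl]-2,3-bis(4-methoxybenzylidene)butane-1,4-dione (α,α'-bichalcone) | O=C(c1c(O)cc(OCc2ccccc2)cc1OCc1ccccc1)/C(=C/c1ccc(OC)cc1)/C(=C\c1ccc(OC)cc1)C(=O)c1c(O)cc(OCc2ccccc2)cc1OCc1ccccc1 | intermediate
7 | (2R,3R)-5,7-bis(benzyloxy)-3-[(E)-3-[2,4-bis(benzyloxy)-6-hydroxyphenyl]-1-(4-methoxyphenyl)-3-oxoprop-1-en-2-yl]-2-(4-methoxyphenyl)chroman-4-one (2,3-cis) | COc1ccc([C@@H]2Oc3cc(OCc4ccccc4)cc(OCc4ccccc4)c3C(=O)[C@@H]2/C(=C\c2ccc(OC)cc2)C(=O)c2c(O)cc(OCc3ccccc3)cc2OCc2ccccc2)cc1 | intermediate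
8 | (2R,3R,2''R,3''R)-5,5'',7,7''-tetrakis(benzyloxy)-2,2''-bis(4-methoxyphenyl)-[3,3''-bichromane]-4,4''-dione (cis,cis) | COc1ccc([C@@H]2Oc3cc(OCc4ccccc4)cc(OCc4ccccc4)c3C(=O)[C@@H]2[C@H]2C(=O)c3c(OCc4ccccc4)cc(OCc4ccccc4)cc3O[C@H]2c2ccc(OC)cc2)cc1 | intermediate
9 | (2R,3R,2''R,3''R)-5,5'',7,7''-tetrahydroxy-2,2''-bis(4-methoxyphenyl)-[3,3''-bichromane]-4,4''-dione | COc1ccc([C@@H]2Oc3cc(O)cc(O)c3C(=O)[C@@H]2[C@H]2C(=O)c3c(O)cc(O)cc3O[C@H]2c2ccc(OC)cc2)cc1 | intermediate
10 | (2R,3R,2''R,3''R)-5,5'',7-trihydroxy-7''-methoxy-2,2''-bis(4-methoxyphenyl)-[3,3''-bichromane]-4,4''-dione | COc1ccc([C@@H]2Oc3cc(O)cc(O)c3C(=O)[C@@H]2[C@H]2C(=O)c3c(O)cc(OC)cc3O[C@H]2c2ccc(OC)cc2)cc1 | target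

**Totals**
Total step count: 5. Longest linear sequence: 5 (1 → 3 → 6 → 8 → 9 → 10).

**Steps most likely to fail, with fallbacks**

Step 3 (twofold asymmetric closure; risk of poor cis selectivity or ee). The fallback sets out from 6 and returns at 8. Oxidative cyclisation of 6 (cat. I2, DMSO, 120 °C) gives 5,5'',7,7''-tetrakis(benzyloxy)-2,2''-bis(4-methoxyphenyl)-4H,4''H-[3,3''-bichromene]-4,4''-dione F1. A homogeneous asymmetric hydrogenation of both C2=C3 bonds (chiral Ru(II)–NHC catalyst of the kind used for flavones and chromones, H2 under pressure) then gives 8. The cis relationship follows from syn delivery of H2 and the catalyst sets the face; benzyl ethers survive a homogeneous Ru catalyst. The hindered tetrasubstituted alkenes are the weak point of this fallback.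

Step 2 (twofold aldol condensation on a 1,4-diketone; risk of alkene migration to the ene-dione or of stopping at 5). The fallback sets out from 4 and returns at 6; the C3–C3'' bond is then bought as the central bond of succinate. A double Stobbe condensation of 4 with diethyl succinate (NaOEt, EtOH, reflux; then aq. NaOH) gives (2E,3E)-2,3-bis(4-methoxybenzylidene)succinic acid F2. Coupling with MeNH(OMe)·HCl (EDC·HCl, HOBt, i-Pr2NEt) gives (2E,3E)-N1,N4-dimethoxy-2,3-bis(4-methoxybenzylidene)-N1,N4-dimethylsuccinamide F3. Separately, NBS bromination of commercial 1,3,5-tris(benzyloxy)benzene gives 2-bromo-1,3,5-tris(benzyloxy)benzene F4. Br/Li exchange of F4 (n-BuLi, THF, −78 °C) and addition to F3 gives (2E,3E)-2,3-bis(4-methoxybenzylidene)-1,4-bis[2,4,6-tris(benzyloxy)phenyl]butane-1,4-dione F5. BCl3 (2.2 equiv, CH2Cl2, −78 °C) then removes one carbonyl-chelated ortho-benzyl group per ring and gives 6.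

Step 1 (oxidative coupling of a dianion carrying a free phenoxide; risk of phenoxide oxidation or benzofuranone formation). The fallback sets out from 1 (with 4) and returns at 6; it moves the oxidative coupling to a substrate without a free phenol. Claisen–Schmidt condensation of 1 with 4 (KOH, EtOH) gives (E)-1-[2,4-bis(benzyloxy)-6-hydroxyphenyl]-3-(4-methoxyphenyl)prop-2-en-1-one F6. Cyclisation (NaOAc, EtOH, reflux) gives rac-5,7-bis(benzyloxy)-2-(4-methoxyphenyl)chroman-4-one F7. Enolate formation (LDA, THF, −78 °C) and CuCl2 oxidation give 5,5'',7,7''-tetrakis(benzyloxy)-2,2''-bis(4-methoxyphenyl)-[3,3''-bichromane]-4,4''-dione as a stereoisomer mixture F8. Twofold E1cB ring opening (KOH, EtOH; then cold AcOH) erases those stereocentres and gives 6.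

**Further compounds**
F1 | step 3 | 5,5'',7,7''-tetrakis(benzyloxy)-2,2''-bis(4-methoxyphenyl)-4H,4''H-[3,3''-bichromene]-4,4''-dione | COc1ccc(-c2oc3cc(OCc4ccccc4)cc(OCc4ccccc4)c3c(=O)c2-c2c(-c3ccc(OC)cc3)oc3cc(OCc4ccccc4)cc(OCc4ccccc4)c3c2=O)cc1
F2 | step 2 | (2E,3E)-2,3-bis(4-methoxybenzylidene)succinic acid | COc1ccc(/C=C(C(=O)O)\C(=C/c2ccc(OC)cc2)C(=O)O)cc1
F3 | step 2 | (2E,3E)-N1,N4-dimethoxy-2,3-bis(4-methoxybenzylidene)-N1,N4-dimethylsuccinamide | COc1ccc(/C=C(C(=O)N(C)OC)\C(=C/c2ccc(OC)cc2)C(=O)N(C)OC)cc1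
F4 | step 2 | 2-bromo-1,3,5-tris(benzyloxy)benzene | Brc1c(OCc2ccccc2)cc(OCc2ccccc2)cc1OCc1ccccc1
F5 | step 2 | (2E,3E)-2,3-bis(4-methoxybenzylidene)-1,4-bis[2,4,6-tris(benzyloxy)phenyl]butane-1,4-dione | O=C(c1c(OCc2ccccc2)cc(OCc2ccccc2)cc1OCc1ccccc1)/C(=C/c1ccc(OC)cc1)/C(=C\c1ccc(OC)cc1)C(=O)c1c(OCc2ccccc2)cc(OCc2ccccc2)cc1OCc1ccccc1
F6 | step 1 | (E)-1-[2,4-bis(benzyloxy)-6-hydroxyphenyl]-3-(4-methoxyphenyl)prop-2-en-1-one | COc1ccc(/C=C/C(=O)c2c(O)cc(OCc3ccccc3)cc2OCc2ccccc2)cc1
F7 | step 1 | rac-5,7-bis(benzyloxy)-2-(4-methoxyphenyl)chroman-4-one | COc1ccc(C2CC(=O)c3c(OCc4ccccc4)cc(OCc4ccccc4)cc3O2)cc1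
F8 | step 1 | 5,5'',7,7''-tetrakis(benzyloxy)-2,2''-bis(4-methoxyphenyl)-[3,3''-bichromane]-4,4''-dione, stereoisomer mixture | COc1ccc(C2Oc3cc(OCc4ccccc4)cc(OCc4ccccc4)c3C(=O)C2C2C(=O)c3c(OCc4ccccc4)cc(OCc4ccccc4)cc3OC2c2ccc(OC)cc2)cc1
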